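## The problem

The target (28) is a trans-clerodane ester. Ring A (C1–C5, C10) and ring B (C5–C10) are trans-fused; ring A holds the C3=C4 alkene with C18, ring B the cis methyls C17 (on C8) and C20 (on C9), and C9 carries a chain C11–C16 ending in an E trisubstituted alkene whose C15 oxygen is acylated by icosanoic acid and whose C16 hydroxyl is free. Clerodane numbering is used throughout; β is the face of H10 and C11, α the face of C17, C19 and C20. Four stereocentres must be set: C8 and C9 are vicinal and C9 is quaternary, and C5 is a second quaternary centre whose methyl C19 is 1,3-diaxial to C20 and trans to H10. C8 and C9 can be set as a pair without reference to anything else, but C20 shields exactly the face of C5 that C19 must occupy, so C19 has to be delivered from a temporary oxygen at C4, and C5 then fixes C10. The icosanoate, the two allylic C–O bonds and the chain alkene will not survive hydrides, organometallic reagents, strong base or strong acid, and C3=C4 can migrate under acid; the chain is therefore joined late, with its two oxygens already told apart. O15 and O16 are trans across C13=C14, so the acyl group cannot migrate to the free hydroxyl. The enabling feature is ring B: its C8–C9 unit (cis methyls, one-carbon branch on the quaternary carbon) is (E)-2-methylbut-2-enal in all but oxidation level, and its C7–C6–C5–C10 unit is the diene of a 2-vinylcyclohexene that already contains ring A, so C7–C8 and C9–C10 are the two bonds of a [4+2] cycloaddition.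

## Retrosynthesis

**O–Si and O–acyl (28 ⇒ 27 ⇒ 25 + 26).** The C16 O–Si bond and then the C15 O–acyl bond are cut first. Acylating before the cross-coupling would expose an allylic ester to zerovalent palladium and aqueous base; acylating afterwards only asks a primary allylic alcohol to react beside a silyl ether. Alcohol 25 lacks the C20 acid 26, and the forward steps are a carbodiimide esterification and an acidic fluoride desilylation that leaves the ester alone.

**C12–C13 (25 ⇒ 19 + 23, through borane 24).** Cutting the sp3–sp2 bond separates the hydrocarbon core 19 from the four-carbon iodide 23, in which the alkene geometry and the distinction between O15 (free) and O16 (silylated) are already fixed. A cut at C13=C14 would leave the geometry to an olefination, and a cut at C11–C12 would demand alkylation at a neopentyl carbon. The forward reaction must hydroborate the vinyl group of 19 without touching C3=C4 and couple with retention of geometry.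

**C–I, C–H and O–Si of the chain piece (23 ⇒ 21 ⇒ 20).** Trans-hydroalumination of the propargylic alcohol 21, directed by its free hydroxyl, and iodinolysis (through alanate 22) give the Z iodide. Monosilylation of the symmetric diol 20 supplies 21, so the two oxygens are told apart in the first step.

**C4–C18 and C11=C12 (19 ⇒ 18 ⇒ 16 ⇒ 15 ⇒ 14).** C18 is cut at the enol triflate 18 of ketone 16 (through enolate 17). Because C5 is quaternary the ketone can enolise only toward C3, which fixes the alkene position, whereas methyl addition and dehydration would give alkene mixtures. The vinyl group comes from keto aldehyde 15 by methylenation, and 15 from diol 14 by one double oxidation.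

**C5–C19 and C10–H (14 ⇒ 13 ⇒ 12 ⇒ 11).** With the alkene at C5=C10, C4 is an endocyclic allylic carbon, and an α oxygen on it can reach only the α face. A bromomethylsilyl ether (12) then delivers C19 to C5 by 5-exo radical closure (13), the C10 radical takes hydrogen anti to C19 and C20, and fluoride turns the C–Si bond into C–H while also freeing C11–OH (14). The cut removes one carbon and two stereocentres and asks for cis delivery across the tether and trans hydrogen transfer.

**Adjustment of the cycloadduct (11 ⇒ 10 ⇒ 9 ⇒ 8 ⇒ 7 ⇒ 6).** No skeletal bond is cut. The 4α carbinol of 11 comes from enone 10 by reagent-controlled reduction, since C8 and C9 are too remote to steer it. Enone 10 comes from the exocyclic-type enone 9 by isomerisation into the ring, 9 from ketal 8 by hydrolysis, and 8 from aldehyde 6 by reduction (7) and silylation. Because C10 becomes sp2 in 10, the exo/endo ratio of the cycloaddition is no longer critical; C8 and C9 are untouched.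

**C7–C8 and C9–C10 (6 ⇒ 4 + 5).** Both ring B bonds are cut at once, which reduces a bicyclic aldehyde with three stereocentres to an achiral diene (4) and an achiral enal (5). Cutting C8–C9 or C5–C10 instead would leave the vicinal methyl pair or the ring fusion to separate steps. The forward reaction must join the β-carbon of 5 to the vinyl terminus of 4 and choose one enal face under catalyst control.

**Diene (4 ⇒ 3 ⇒ 2 ⇒ 1).** The vinyl–ring bond is cut at iodide 3, which comes from cyclohex-2-en-1-one (1) by α-iodination (2) and ketalisation. The ketal keeps the diene from dimerising as an enone, keeps its two faces equivalent and marks C4 for the later relay.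

## Roads not taken

**Alternative 1:** The cut is C5–C19 together with C10–H across a C5=C10 alkene. Bromomethylsilyl ether A2, made from a Birch-derived octalin, would be treated with Bu3SnH and AIBN to give siloxane A1. The merit is a geometrically sound delivery: the C4 oxygen is on an endocyclic allylic carbon, so C19 must enter cis to it, and hydrogen transfer to C10 anti to C19 gives the trans fusion. A1 also already contains C12, which saves the methylenation that the chosen plan needs. The weak point is upstream: the Birch-derived octalin must already hold C8 and quaternary C9 as a single enantiomer, and that road has no equally direct way to make this pair. The chosen plan adopts the same reaction type as step 11 on 12. What the chosen plan sets against it is a single catalytic step that builds ring B with C8 and C9 from 4 and 5.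

**Alternative 2:** The cuts are C9–C10 and C4–C5. Acyclic trienal A4 would be folded by Me2AlCl so that the C5=C10 alkene attacks the activated enal at C9 and the vinylsilane captures the C5 cation with loss of silicon, giving aldehyde A3. If it works it is the shortest route of all: both rings, C5, C9, C10, the C3=C4 alkene and the C11–C12 aldehyde arise in one step, with no late angular methylation and no protecting groups on the core. In this it is clearly better than the chosen plan. Its weak points are that all new stereocentres depend on one resident centre (C8), on the Z geometry of an enal that can isomerise under the Lewis acid, and on a chair–chair fold that must place two methyl groups 1,3-diaxial. The closure also forms two quaternary carbons, so proton loss or monocyclisation can compete, and A4 needs three geometrically defined trisubstituted alkenes. The chosen plan is longer but sets C8/C9 in a catalytic reaction and builds C5 and C10 stepwise.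

**Alternative 3:** The cut is C4–C5. Vinyl iodide A6, a ring B enone acylated at C10, would give a C4 vinyl radical with (Me3Si)3SiH and AIBN; this adds 6-endo to C5 and the C10 radical takes hydrogen, giving ketone A5. The merits are that quaternary C5, the C3=C4 alkene and C18 arise in one step, that attack at C5 anti to C20 is the sterically preferred sense, and that C10 is epimerisable next to the C1 carbonyl; in these respects it is as good as or better than the chosen relay. The weak points are 5-exo attack at C10 competing with 6-endo closure, the later removal of the C1 carbonyl next to the ring fusion, and the need for an enantioselective route to the ring B enone with C8 and C9 in place. The chosen plan sets against it a catalytic entry to C8/C9 and a C4 oxygen that is later put to use rather than removed.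

Key step: step 4

Assumption: the (S)-configured oxazaborolidinium salt is taken to leave the Cα re face of the s-trans enal open (formyl C–H···O binding model), which is the sense needed for (8R,9S); if the opposite sense were found, the (R)-catalyst would be used and nothing else would change.

## Route

Step 1
Reactants: 1 cyclohex-2-en-1-one
Product: 2 2-iodocyclohex-2-en-1-one
Conditions: I2, pyridine, CH2Cl2, 0 °C → rt
Reagents that add atoms: iodine, SMILES II
Why: α-Iodination of a cyclic enone by conjugate addition of pyridine, iodination of the enolate and elimination; a standard reaction of cyclohex-2-enone.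

Step 2
Reactants: 2 2-iodocyclohex-2-en-1-one
Product: 3 6-iodo-1,4-dioxaspiro[4.5]dec-6-ene
Conditions: HOCH2CH2OH, p-TsOH (cat.), benzene, reflux, Dean–Stark
Reagents that add atoms: ethane-1,2-diol, SMILES OCCO
Why: Acid-catalysed ketalisation with azeotropic removal of water; with a 2-halo enone the double bond stays where it is, as known for the bromo and iodo analogues.

Step 3
Reactants: 3 6-iodo-1,4-dioxaspiro[4.5]dec-6-ene
Product: 4 6-ethenyl-1,4-dioxaspiro[4.5]dec-6-ene
Conditions: Bu3SnCH=CH2, Pd(PPh3)4 (cat.), CuI (cat.), DMF, 60 °C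
Reagents that add atoms: tributyl(ethenyl)stannane, SMILES C=C[Sn](CCCC)(CCCC)CCCC
Why: Stille coupling of an alkenyl iodide with a vinylstannane under neutral conditions that leave the ketal intact; the diene is stored cold and used promptly.

Step 4
Reactants: 4 6-ethenyl-1,4-dioxaspiro[4.5]dec-6-ene; 5 (E)-2-methylbut-2-enal
Product: 6 (4a'R,5'S,6'R)-5',6'-dimethyl-3',4',4a',5',6',7'-hexahydro-2'H-spiro[1,3-dioxolane-2,1'-naphthalene]-5'-carbaldehyde
Conditions: (S)-B-(2-methylphenyl)-diphenylprolinol oxazaborolidine (20 mol %), Tf2NH (18 mol %), CH2Cl2, −78 → −40 °C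
Reagents that add atoms: none
Why: The cationic boron of the triflimide-activated oxazaborolidine binds the formyl oxygen of s-trans 5 (with a formyl C–H···O contact to the ring oxygen), lowers its LUMO and screens one face with a phenyl group, and the cycloaddition is a concerted but asynchronous [4+2] in which C7–C8 leads. The closest known reaction type is the oxazaborolidinium-catalysed enantioselective Diels–Alder reaction of 2-substituted enals with 2-substituted and 1,2-disubstituted dienes. Ring B closes in a six-membered suprafacial–suprafacial pericyclic mode by forming C7–C8 and C9–C10. C8 and C9 are set together: their cis methyl relationship is copied from the E geometry of 5, and their absolute sense comes from the catalyst, which leaves the Cα re face open. C10 follows from the exo-formyl transition state, in which the coordinated formyl group points away from the C4 dioxolane and the α-methyl lies under the diene. The step needs regioselectivity (the β-carbon of 5 to the unhindered vinyl terminus C7, as with vinylcyclohexene dienes) and π-facial selectivity; it does not depend critically on the exo/endo ratio, because C10 is set again in step 11. The achiral ketal keeps the two diene faces equivalent and favours the s-cis rotamer, since C7 would clash with the dioxolane in the s-trans form.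

Step 5
Reactants: 6 (4a'R,5'S,6'R)-5',6'-dimethyl-3',4',4a',5',6',7'-hexahydro-2'H-spiro[1,3-dioxolane-2,1'-naphthalene]-5'-carbaldehyde
Product: 7 [(4a'R,5'S,6'R)-5',6'-dimethyl-3',4',4a',5',6',7'-hexahydro-2'H-spiro[1,3-dioxolane-2,1'-naphthalen]-5'-yl]methanol
Conditions: NaBH4, MeOH, 0 °C
Reagents that add atoms: none
Why: Borohydride reduction of the aldehyde on quaternary C9; ketal and alkene are inert and no stereocentre is formed.

Step 6
Reactants: 7 [(4a'R,5'S,6'R)-5',6'-dimethyl-3',4',4a',5',6',7'-hexahydro-2'H-spiro[1,3-dioxolane-2,1'-naphthalen]-5'-yl]methanol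
Product: 8 {[(4a'R,5'S,6'R)-5',6'-dimethyl-3',4',4a',5',6',7'-hexahydro-2'H-spiro[1,3-dioxolane-2,1'-naphthalen]-5'-yl]methoxy}tri(propan-2-yl)silane
Conditions: TIPSCl, imidazole, DMAP (cat.), DMF, 40 °C
Reagents that add atoms: chlorotri(propan-2-yl)silane, SMILES CC(C)[Si](Cl)(C(C)C)C(C)C
Why: Silylation of the primary alcohol with a bulky, acid-stable group that survives steps 7 to 11 and keeps the C11 oxygen out of the silylation of step 10.

Step 7
Reactants: 8 {[(4a'R,5'S,6'R)-5',6'-dimethyl-3',4',4a',5',6',7'-hexahydro-2'H-spiro[1,3-dioxolane-2,1'-naphthalen]-5'-yl]methoxy}tri(propan-2-yl)silane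
Product: 9 (4aR,5S,6R)-5,6-dimethyl-5-{[tri(propan-2-yl)silyl]oxymethyl}-3,4,4a,5,6,7-hexahydronaphthalen-1(2H)-one
Conditions: 1 M HCl, THF, rt
Reagents that add atoms: water, SMILES O
Why: Hydrolysis of the allylic ketal to the conjugated C4 ketone; the primary TIPS ether tolerates dilute acid and C9 has no hydrogen that could epimerise.

Step 8
Reactants: 9 (4aR,5S,6R)-5,6-dimethyl-5-{[tri(propan-2-yl)silyl]oxymethyl}-3,4,4a,5,6,7-hexahydronaphthalen-1(2H)-one
Product: 10 (5S,6R)-5,6-dimethyl-5-{[tri(propan-2-yl)silyl]oxymethyl}-3,4,5,6,7,8-hexahydronaphthalen-1(2H)-one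
Conditions: RhCl3·3H2O (5 mol %), EtOH, 80 °C
Reagents that add atoms: none
Why: Rhodium-hydride addition and elimination moves the C5=C6 bond into the tetrasubstituted C5=C10 position inside the cyclohexenone, the known isomerisation of 2-alkylidenecycloalkanones to the more stable endocyclic enones; C8 and C9 are untouched and any endo cycloadduct converges on the same enone.

Step 9
Reactants: 10 (5S,6R)-5,6-dimethyl-5-{[tri(propan-2-yl)silyl]oxymethyl}-3,4,5,6,7,8-hexahydronaphthalen-1(2H)-one
Product: 11 (1R,5S,6R)-5,6-dimethyl-5-{[tri(propan-2-yl)silyl]oxymethyl}-1,2,3,4,5,6,7,8-octahydronaphthalen-1-ol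
Conditions: (S)-2-methyl-CBS-oxazaborolidine (20 mol %), catecholborane, toluene, −78 °C
Reagents that add atoms: none
Why: CBS reduction of a 2-substituted cyclohexenone, in which the alkenyl side acts as the large group; the (S)-catalyst delivers hydride to the β face and gives the 4α (1R) carbinol under reagent control, since C8 and C9 are too far away to interfere.

Step 10
Reactants: 11 (1R,5S,6R)-5,6-dimethyl-5-{[tri(propan-2-yl)silyl]oxymethyl}-1,2,3,4,5,6,7,8-octahydronaphthalen-1-ol
Product: 12 (bromomethyl){[(1R,5S,6R)-5,6-dimethyl-5-{[tri(propan-2-yl)silyl]oxymethyl}-1,2,3,4,5,6,7,8-octahydronaphthalen-1-yl]oxy}dimethylsilane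
Conditions: BrCH2SiMe2Cl, Et3N, DMAP (cat.), CH2Cl2, 0 °C
Reagents that add atoms: (bromomethyl)chlorodimethylsilane, SMILES C[Si](C)(Cl)CBr
Why: Silylation of the secondary allylic alcohol installs the one-carbon radical precursor on the 4α oxygen.

Step 11
Reactants: 12 (bromomethyl){[(1R,5S,6R)-5,6-dimethyl-5-{[tri(propan-2-yl)silyl]oxymethyl}-1,2,3,4,5,6,7,8-octahydronaphthalen-1-yl]oxy}dimethylsilane
Product: 13 trans-fused siloxane with a 2,2-dimethyl-1-oxa-2-silacyclopentane ring across C4–C5 (oxygen on C4 α; ring CH2 = C19 on C5 α; H10 β; C17 and C20 α; CH2OTIPS on C9 β)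
Conditions: Bu3SnH (slow addition), AIBN (cat.), benzene, 80 °C
Reagents that add atoms: none
Why: Bromine abstraction gives the α-silyl radical, which adds 5-exo-trig to C5 of the tetrasubstituted alkene (silicon-tethered radical cyclisation of an allylic bromomethylsilyl ether); the five-membered ring forms cis-fused to ring A, so C19 enters on the α face, and the tertiary C10 radical takes hydrogen from Bu3SnH on the β face, anti to C19 and C20, giving the trans-decalin.

Step 12
Reactants: 13 trans-fused siloxane
Product: 14 (1R,4aR,5S,6R,8aR)-5-(hydroxymethyl)-5,6,8a-trimethyldecahydronaphthalen-1-ol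
Conditions: TBAF, DMF, 70 °C
Reagents that add atoms: none
Why: Fluoride attacks silicon, and the pentacoordinate siliconate next to the C4 alkoxide undergoes protodesilylation of the C19–Si bond, the known second half of the reductive-methylation sequence; the primary TIPS ether is cleaved in the same operation and no stereocentre is touched.

Step 13
Reactants: 14 (1R,4aR,5S,6R,8aR)-5-(hydroxymethyl)-5,6,8a-trimethyldecahydronaphthalen-1-ol
Product: 15 (1S,2R,4aR,8aR)-1,2,4a-trimethyl-5-oxodecahydronaphthalene-1-carbaldehyde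
Conditions: Dess–Martin periodinane, CH2Cl2, rt
Reagents that add atoms: none
Why: Dess–Martin oxidation of both hydroxyl groups; the aldehyde sits on quaternary C9 and the ketone on quaternary C5, so neither can epimerise.

Step 14
Reactants: 15 (1S,2R,4aR,8aR)-1,2,4a-trimethyl-5-oxodecahydronaphthalene-1-carbaldehyde
Product: 16 (4aR,5S,6R,8aR)-5-ethenyl-5,6,8a-trimethyloctahydronaphthalen-1(2H)-one
Conditions: Ph3PCH3Br, KN(SiMe3)2, THF, −78 → 0 °C
Reagents that add atoms: methyltriphenylphosphonium bromide, SMILES C[P+](c1ccccc1)(c1ccccc1)c1ccccc1.[Br-]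
Why: Wittig methylenation; the unstabilised ylide reacts with the aldehyde much faster than with the ketone flanked by quaternary C5, so one equivalent at low temperature is chemoselective.

Step 15
Reactants: 16 (4aR,5S,6R,8aR)-5-ethenyl-5,6,8a-trimethyloctahydronaphthalen-1(2H)-one
Product: 18 (4aR,5S,6R,8aR)-5-ethenyl-5,6,8a-trimethyl-3,4,4a,5,6,7,8,8a-octahydronaphthalen-1-yl trifluoromethanesulfonate, via potassium enolate 17 (not isolated)
Conditions: KN(SiMe3)2, THF, −78 °C; then PhNTf2
Reagents that add atoms: N-phenylbis(trifluoromethanesulfonimide), SMILES O=S(=O)(N(c1ccccc1)S(=O)(=O)C(F)(F)F)C(F)(F)F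
Why: Enolisation can only occur toward C3 because C5 is quaternary; O-sulfonylation of the enolate fixes the C3=C4 double bond as the enol triflate.

Step 16
Reactants: 18 (4aR,5S,6R,8aR)-5-ethenyl-5,6,8a-trimethyl-3,4,4a,5,6,7,8,8a-octahydronaphthalen-1-yl trifluoromethanesulfonate
Product: 19 (1S,2R,4aR,8aR)-1-ethenyl-1,2,4a,5-tetramethyl-1,2,3,4,4a,7,8,8a-octahydronaphthalene
Conditions: Me2CuLi (CuI, MeLi), THF, −20 → 0 °C
Reagents that add atoms: methyllithium (used as Me2CuLi), SMILES [Li]C
Why: Coupling of an alkenyl triflate with a lithium dialkylcuprate replaces the triflate by methyl without moving the double bond and installs C18; the vinyl group is inert.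

Step 17
Reactants: 20 but-2-yne-1,4-diol
Product: 21 4-{[tert-butyl(dimethyl)silyl]oxy}but-2-yn-1-ol
Conditions: TBSCl, imidazole, THF, 0 °C → rt (diol in excess)
Reagents that add atoms: tert-butyl(chloro)dimethylsilane, SMILES CC(C)(C)[Si](C)(C)Cl
Why: Statistical monosilylation of a symmetric diol used in excess; the unreacted diol is washed out with water.

Step 18
Reactants: 21 4-{[tert-butyl(dimethyl)silyl]oxy}but-2-yn-1-ol
Product: 23 (Z)-4-{[tert-butyl(dimethyl)silyl]oxy}-3-iodobut-2-en-1-ol, via sodium alkenylalanate 22 (not isolated)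
Conditions: NaAlH2(OCH2CH2OMe)2 (Red-Al), THF, 0 °C; then I2, −78 °C
Reagents that add atoms: iodine, SMILES II
Why: Hydroxyl-directed trans-hydroalumination of the propargylic alcohol puts hydrogen on the proximal and aluminium on the distal alkyne carbon; iodinolysis with retention gives the Z iodide, which fixes the later E geometry of C13=C14 and leaves the C15 hydroxyl free and the C16 oxygen silylated.

Step 19
Reactants: 19 (1S,2R,4aR,8aR)-1-ethenyl-1,2,4a,5-tetramethyl-1,2,3,4,4a,7,8,8a-octahydronaphthalene; 23 (Z)-4-{[tert-butyl(dimethyl)silyl]oxy}-3-iodobut-2-en-1-ol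
Product: 25 (2E)-4-{[tert-butyl(dimethyl)silyl]oxy}-3-{2-[(1S,2R,4aR,8aR)-1,2,4a,5-tetramethyl-1,2,3,4,4a,7,8,8a-octahydronaphthalen-1-yl]ethyl}but-2-en-1-ol, via B-alkyl-9-borabicyclononane 24 (not isolated)
Conditions: 9-BBN, THF, rt → 50 °C; then 23, Pd(dppf)Cl2 (cat.), AsPh3, Cs2CO3, DMF/H2O, rt
Reagents that add atoms: none
Why: Anti-Markovnikov hydroboration of the monosubstituted vinyl group by 9-BBN (the hindered trisubstituted C3=C4 alkene does not react), then B-alkyl Suzuki–Miyaura coupling with the alkenyl iodide with retention of geometry; this forms C12–C13 and tolerates the free hydroxyl.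

Step 20
Reactants: 25 (2E)-4-{[tert-butyl(dimethyl)silyl]oxy}-3-{2-[(1S,2R,4aR,8aR)-1,2,4a,5-tetramethyl-1,2,3,4,4a,7,8,8a-octahydronaphthalen-1-yl]ethyl}but-2-en-1-ol; 26 icosanoic acid
Product: 27 (2E)-4-{[tert-butyl(dimethyl)silyl]oxy}-3-{2-[(1S,2R,4aR,8aR)-1,2,4a,5-tetramethyl-1,2,3,4,4a,7,8,8a-octahydronaphthalen-1-yl]ethyl}but-2-en-1-yl icosanoate
Conditions: EDC·HCl, DMAP, CH2Cl2, rt
Reagents that add atoms: none
Why: Steglich esterification of the only free hydroxyl (C15) under neutral conditions that do not ionise the allylic C–O bond or move C3=C4.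

Step 21
Reactants: 27 (2E)-4-{[tert-butyl(dimethyl)silyl]oxy}-3-{2-[(1S,2R,4aR,8aR)-1,2,4a,5-tetramethyl-1,2,3,4,4a,7,8,8a-octahydronaphthalen-1-yl]ethyl}but-2-en-1-yl icosanoate
Product: 28 (2E)-4-hydroxy-3-{2-[(1S,2R,4aR,8aR)-1,2,4a,5-tetramethyl-1,2,3,4,4a,7,8,8a-octahydronaphthalen-1-yl]ethyl}but-2-en-1-yl icosanoate
Conditions: HF·pyridine, THF/pyridine, 0 °C
Reagents that add atoms: none
Why: Buffered fluoride cleaves the primary allylic TBS ether without hydrolysing the ester; the acyl group cannot migrate because O15 and O16 are trans across C13=C14.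

## Compound list

1 | cyclohex-2-en-1-one | O=C1C=CCCC1 | starting material
2 | 2-iodocyclohex-2-en-1-one | O=C1C(I)=CCCC1 | intermediate
3 | 6-iodo-1,4-dioxaspiro[4.5]dec-6-ene | IC1=CCCCC12OCCO2 | intermediate
4 | 6-ethenyl-1,4-dioxaspiro[4.5]dec-6-ene | C=CC1=CCCCC12OCCO2 | intermediate
5 | (E)-2-methylbut-2-enal | C/C=C(\C)C=O | starting material
6 | (4a'R,5'S,6'R)-5',6'-dimethyl-3',4',4a',5',6',7'-hexahydro-2'H-spiro[1,3-dioxolane-2,1'-naphthalene]-5'-carbaldehyde (8R,9S,10R in clerodane numbering; formyl and H10 β) | O=C[C@@]1(C)[C@H](C)CC=C2C3(OCCO3)CCC[C@H]12 | intermediate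
7 | [(4a'R,5'S,6'R)-5',6'-dimethyl-3',4',4a',5',6',7'-hexahydro-2'H-spiro[1,3-dioxolane-2,1'-naphthalen]-5'-yl]methanol | OC[C@@]1(C)[C@H](C)CC=C2C3(OCCO3)CCC[C@H]12 | intermediate
8 | {[(4a'R,5'S,6'R)-5',6'-dimethyl-3',4',4a',5',6',7'-hexahydro-2'H-spiro[1,3-dioxolane-2,1'-naphthalen]-5'-yl]methoxy}tri(propan-2-yl)silane | CC(C)[Si](OC[C@@]1(C)[C@H](C)CC=C2C3(OCCO3)CCC[C@H]12)(C(C)C)C(C)C | intermediate
9 | (4aR,5S,6R)-5,6-dimethyl-5-{[tri(propan-2-yl)silyl]oxymethyl}-3,4,4a,5,6,7-hexahydronaphthalen-1(2H)-one | CC(C)[Si](OC[C@@]1(C)[C@H](C)CC=C2C(=O)CCC[C@H]12)(C(C)C)C(C)C | intermediate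
10 | (5S,6R)-5,6-dimethyl-5-{[tri(propan-2-yl)silyl]oxymethyl}-3,4,5,6,7,8-hexahydronaphthalen-1(2H)-one | CC(C)[Si](OC[C@@]1(C)[C@H](C)CCC2=C1CCCC2=O)(C(C)C)C(C)C | intermediate
11 | (1R,5S,6R)-5,6-dimethyl-5-{[tri(propan-2-yl)silyl]oxymethyl}-1,2,3,4,5,6,7,8-octahydronaphthalen-1-ol (4α-OH) | CC(C)[Si](OC[C@@]1(C)[C@H](C)CCC2=C1CCC[C@H]2O)(C(C)C)C(C)C | intermediate
12 | (bromomethyl){[(1R,5S,6R)-5,6-dimethyl-5-{[tri(propan-2-yl)silyl]oxymethyl}-1,2,3,4,5,6,7,8-octahydronaphthalen-1-yl]oxy}dimethylsilane | CC(C)[Si](OC[C@@]1(C)[C@H](C)CCC2=C1CCC[C@H]2O[Si](C)(C)CBr)(C(C)C)C(C)C | intermediate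
13 | trans-fused siloxane: 2,2-dimethyl-1-oxa-2-silacyclopentane ring across C4–C5 (O on C4 α, CH2 = C19 on C5 α), H10 β, C17 and C20 α, CH2OTIPS on C9 β | CC(C)[Si](OC[C@@]1(C)[C@H](C)CC[C@@]2(C[Si](C)(C)O3)[C@H]3CCC[C@H]12)(C(C)C)C(C)C | intermediate
14 | (1R,4aR,5S,6R,8aR)-5-(hydroxymethyl)-5,6,8a-trimethyldecahydronaphthalen-1-ol | OC[C@@]1(C)[C@H](C)CC[C@@]2(C)[C@H](O)CCC[C@H]12 | intermediate
15 | (1S,2R,4aR,8aR)-1,2,4a-trimethyl-5-oxodecahydronaphthalene-1-carbaldehyde | O=C[C@@]1(C)[C@H](C)CC[C@@]2(C)C(=O)CCC[C@H]12 | intermediate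
16 | (4aR,5S,6R,8aR)-5-ethenyl-5,6,8a-trimethyloctahydronaphthalen-1(2H)-one | C=C[C@@]1(C)[C@H](C)CC[C@@]2(C)C(=O)CCC[C@H]12 | intermediate
17 | potassium (4aR,5S,6R,8aR)-5-ethenyl-5,6,8a-trimethyl-3,4,4a,5,6,7,8,8a-octahydronaphthalen-1-olate | [K+].C=C[C@@]1(C)[C@H](C)CC[C@@]2(C)C([O-])=CCC[C@H]12 | intermediate
18 | (4aR,5S,6R,8aR)-5-ethenyl-5,6,8a-trimethyl-3,4,4a,5,6,7,8,8a-octahydronaphthalen-1-yl trifluoromethanesulfonate | C=C[C@@]1(C)[C@H](C)CC[C@@]2(C)C(OS(=O)(=O)C(F)(F)F)=CCC[C@H]12 | intermediate
19 | (1S,2R,4aR,8aR)-1-ethenyl-1,2,4a,5-tetramethyl-1,2,3,4,4a,7,8,8a-octahydronaphthalene | C=C[C@@]1(C)[C@H](C)CC[C@@]2(C)C(C)=CCC[C@H]12 | intermediate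
20 | but-2-yne-1,4-diol | OCC#CCO | starting material
21 | 4-{[tert-butyl(dimethyl)silyl]oxy}but-2-yn-1-ol | OCC#CCO[Si](C)(C)C(C)(C)C | intermediate
22 | sodium alkenylalanate: 2,2-bis(2-methoxyethoxy)-3-({[tert-butyl(dimethyl)silyl]oxy}methyl)-2,5-dihydro-1,2-oxaaluminol-2-uide | [Na+].COCCO[Al-]1(OCCOC)OCC=C1CO[Si](C)(C)C(C)(C)C | intermediate
23 | (Z)-4-{[tert-butyl(dimethyl)silyl]oxy}-3-iodobut-2-en-1-ol | OC/C=C(\I)CO[Si](C)(C)C(C)(C)C | intermediate
24 | 9-{2-[(1S,2R,4aR,8aR)-1,2,4a,5-tetramethyl-1,2,3,4,4a,7,8,8a-octahydronaphthalen-1-yl]ethyl}-9-borabicyclo[3.3.1]nonane | C(C[C@@]1(C)[C@H](C)CC[C@@]2(C)C(C)=CCC[C@H]12)B1C2CCCC1CCC2 | intermediate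
25 | (2E)-4-{[tert-butyl(dimethyl)silyl]oxy}-3-{2-[(1S,2R,4aR,8aR)-1,2,4a,5-tetramethyl-1,2,3,4,4a,7,8,8a-octahydronaphthalen-1-yl]ethyl}but-2-en-1-ol | OC/C=C(/CO[Si](C)(C)C(C)(C)C)CC[C@@]1(C)[C@H](C)CC[C@@]2(C)C(C)=CCC[C@H]12 | intermediate
26 | icosanoic acid | CCCCCCCCCCCCCCCCCCCC(=O)O | starting material
27 | (2E)-4-{[tert-butyl(dimethyl)silyl]oxy}-3-{2-[(1S,2R,4aR,8aR)-1,2,4a,5-tetramethyl-1,2,3,4,4a,7,8,8a-octahydronaphthalen-1-yl]ethyl}but-2-en-1-yl icosanoate | CCCCCCCCCCCCCCCCCCCC(=O)OC/C=C(/CO[Si](C)(C)C(C)(C)C)CC[C@@]1(C)[C@H](C)CC[C@@]2(C)C(C)=CCC[C@H]12 | intermediate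
28 | (2E)-4-hydroxy-3-{2-[(1S,2R,4aR,8aR)-1,2,4a,5-tetramethyl-1,2,3,4,4a,7,8,8a-octahydronaphthalen-1-yl]ethyl}but-2-en-1-yl icosanoate (CNP0168335.1) | CCCCCCCCCCCCCCCCCCCC(=O)OC/C=C(/CO)CC[C@@]1(C)[C@H](C)CC[C@@]2(C)C(C)=CCC[C@H]12 | target

## Step count and least certain steps

Total: 21 steps. Longest linear sequence: 19 steps (steps 1–16 and 19–21); the chain piece 23 takes two steps (17, 18).

**Step 4 (key step).** The β-substituted enal is a sluggish dienophile, so the strongly acidic catalyst may instead open the allylic ketal or oligomerise the diene; π-facial selectivity may be eroded, and some bonding of the enal β-carbon to C10 instead of C7 is possible. The fallback sets out from 4 and 5 and rejoins at 11. The cycloaddition is run with EtAlCl2 in CH2Cl2 at −78 °C, which should give the racemate, that is 6 together with the mirror-image aldehyde ent-6 F1. Steps 5 to 8 carry the pair through the mirror-image alcohol ent-7 F2, silyl ether ent-8 F3, enone ent-9 F4 and ring-fusion enone ent-10 F5. Step 9 then acts as the resolving step: the (S)-CBS catalyst reduces both enantiomers from the same carbonyl face, so 10 gives 11 and F5 gives the diastereomeric (1R,5R,6S) alcohol F6, which is removed by chromatography.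

**Step 8.** The equilibrium may be reached slowly, the double bond may stop short of the tetrasubstituted position, or the acidic medium may loosen the silyl ether. The fallback sets out from 9 and rejoins at 10. Conjugate reduction with KBH(s-Bu)3 in THF at −78 °C and trapping of the C4–C5 enolate with PhSeBr should give the 5β-phenylselanyl ketone F7. Oxidation with H2O2 gives the selenoxide F8, whose syn elimination toward H10, which is cis to selenium, yields 10; elimination toward C6 only returns 9, which is recycled.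

**Step 11.** The α-silyl radical may be reduced before it closes onto the tetrasubstituted alkene, or hydrogen transfer to C10 may be less face-selective than expected.

**Step 19.** Hydroboration of the vinyl group on quaternary C9 may be slow, and the alkylborane may transmetalate sluggishly, so protodeboronation or reduction of the iodide can compete. The fallback sets out from 19 and rejoins at 25. Hydroboration (through 24) and oxidation with NaOH/H2O2 should give the primary alcohol F9; I2, PPh3 and imidazole give the iodide F10; zinc insertion (Zn, LiCl, THF) gives the alkylzinc iodide F11, which is joined to 23 by Negishi coupling with Pd(OAc)2 and SPhos, a catalyst that tolerates the free hydroxyl.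

## Further compounds

F1 | step 4 | (4a'S,5'R,6'S)-5',6'-dimethyl-3',4',4a',5',6',7'-hexahydro-2'H-spiro[1,3-dioxolane-2,1'-naphthalene]-5'-carbaldehyde (ent-6) | O=C[C@]1(C)[C@@H](C)CC=C2C3(OCCO3)CCC[C@@H]12
F2 | step 4 | [(4a'S,5'R,6'S)-5',6'-dimethyl-3',4',4a',5',6',7'-hexahydro-2'H-spiro[1,3-dioxolane-2,1'-naphthalen]-5'-yl]methanol (ent-7) | OC[C@]1(C)[C@@H](C)CC=C2C3(OCCO3)CCC[C@@H]12
F3 | step 4 | {[(4a'S,5'R,6'S)-5',6'-dimethyl-3',4',4a',5',6',7'-hexahydro-2'H-spiro[1,3-dioxolane-2,1'-naphthalen]-5'-yl]methoxy}tri(propan-2-yl)silane (ent-8) | CC(C)[Si](OC[C@]1(C)[C@@H](C)CC=C2C3(OCCO3)CCC[C@@H]12)(C(C)C)C(C)C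
F4 | step 4 | (4aS,5R,6S)-5,6-dimethyl-5-{[tri(propan-2-yl)silyl]oxymethyl}-3,4,4a,5,6,7-hexahydronaphthalen-1(2H)-one (ent-9) | CC(C)[Si](OC[C@]1(C)[C@@H](C)CC=C2C(=O)CCC[C@@H]12)(C(C)C)C(C)C
F5 | step 4 | (5R,6S)-5,6-dimethyl-5-{[tri(propan-2-yl)silyl]oxymethyl}-3,4,5,6,7,8-hexahydronaphthalen-1(2H)-one (ent-10) | CC(C)[Si](OC[C@]1(C)[C@@H](C)CCC2=C1CCCC2=O)(C(C)C)C(C)C
F6 | step 4 | (1R,5R,6S)-5,6-dimethyl-5-{[tri(propan-2-yl)silyl]oxymethyl}-1,2,3,4,5,6,7,8-octahydronaphthalen-1-ol | CC(C)[Si](OC[C@]1(C)[C@@H](C)CCC2=C1CCC[C@H]2O)(C(C)C)C(C)C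
F7 | step 8 | 5β-phenylselanyl ketone: (4aR,5S,6R)-5,6-dimethyl-8a-(phenylselanyl)-5-{[tri(propan-2-yl)silyl]oxymethyl}octahydronaphthalen-1(2H)-one, selenium cis to H10 | CC(C)[Si](OC[C@@]1(C)[C@H](C)CC[C@]2([Se]c3ccccc3)C(=O)CCC[C@H]12)(C(C)C)C(C)C
F8 | step 8 | selenoxide of F7 (8a-benzeneseleninyl ketone) | CC(C)[Si](OC[C@@]1(C)[C@H](C)CC[C@]2([Se](=O)c3ccccc3)C(=O)CCC[C@H]12)(C(C)C)C(C)C
F9 | step 19 | 2-[(1S,2R,4aR,8aR)-1,2,4a,5-tetramethyl-1,2,3,4,4a,7,8,8a-octahydronaphthalen-1-yl]ethan-1-ol | OCC[C@@]1(C)[C@H](C)CC[C@@]2(C)C(C)=CCC[C@H]12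
F10 | step 19 | (1S,2R,4aR,8aR)-1-(2-iodoethyl)-1,2,4a,5-tetramethyl-1,2,3,4,4a,7,8,8a-octahydronaphthalene | ICC[C@@]1(C)[C@H](C)CC[C@@]2(C)C(C)=CCC[C@H]12
F11 | step 19 | iodo{2-[(1S,2R,4aR,8aR)-1,2,4a,5-tetramethyl-1,2,3,4,4a,7,8,8a-octahydronaphthalen-1-yl]ethyl}zinc | I[Zn]CC[C@@]1(C)[C@H](C)CC[C@@]2(C)C(C)=CCC[C@H]12
A1 | alternative 1 | trans-fused cyclic siloxane with C19 tied to the C4 oxygen through SiMe2 and a C12 TIPS ether | CC(C)[Si](OCC[C@@]1(C)[C@H](C)CC[C@@]2(C[Si](C)(C)O3)[C@H]3CCC[C@H]12)(C(C)C)C(C)C
A2 | alternative 1 | (bromomethyl)dimethylsilyl ether of the 4α-hydroxy C5=C10 octalin with a C12 TIPS ether | CC(C)[Si](OCC[C@@]1(C)[C@H](C)CCC2=C1CCC[C@H]2O[Si](C)(C)CBr)(C(C)C)C(C)C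
A3 | alternative 2 | 2-[(1S,2R,4aR,8aR)-1,2,4a,5-tetramethyl-1,2,3,4,4a,7,8,8a-octahydronaphthalen-1-yl]acetaldehyde | O=CC[C@@]1(C)[C@H](C)CC[C@@]2(C)C(C)=CCC[C@H]12
A4 | alternative 2 | (2Z,4R,7E,11Z)-3,4,7-trimethyl-12-(trimethylsilyl)trideca-2,7,11-trienal | O=C/C=C(/C)[C@H](C)CC/C(C)=C/CC/C=C(/C)[Si](C)(C)C
A5 | alternative 3 | trans-fused 1-oxo clerod-3-ene core with a C12 TIPS ether | CC(C)[Si](OCC[C@@]1(C)[C@H](C)CC[C@@]2(C)C(C)=CCC(=O)[C@H]12)(C(C)C)C(C)C
A6 | alternative 3 | (Z)-4-iodopent-3-enoyl cyclohexene: C1-oxo C10=C5 enone of ring B with C19 on C5, a Z vinyl iodide at C3=C4 and a C12 TIPS ether | CC(C)[Si](OCC[C@@]1(C)[C@H](C)CCC(C)=C1C(=O)C/C=C(/C)I)(C(C)C)C(C)C
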